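## Retrosynthetic overview

1. The route rests on ring C, the central hexasubstituted benzene. Its carbons Cb, Cd and Cf carry oxygen, while Ca (CH2 to butanoyl ring A), Cc (CH2 to propanoyl ring B) and Ce (butanoyl) carry carbon. This strict alternation is what a 3-alkoxycyclobutenone and an ynol ether should give on thermal benzannulation.
2. Last disconnections: the Ce–acyl bond (Friedel–Crafts) and six O-alkyl bonds (BBr3), leading back to a 3-ethoxy-5-methoxyphenol with Ce–H that carries rings A and B as bis(methyl enol ethers).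
3. Key disconnection: ring C is cut at Cb–Cc, Cd–Ce and Ca–Cb into a 4-substituted 3-ethoxycyclobutenone (Cb, Ce, Cf, Ca; ring A on the Ca methylene) and a methyl ynol ether (Cc, Cd; ring B on the Cc methylene). The alkyne oxygen carries methyl, not ethyl, so that no retro-ene loss of ethylene can compete at the temperature the benzannulation needs.
4. Cyclobutenone: butanoylfilicinic acid, Michael addition to tert-butyl acrylate, O-methylation, acid chloride, ketene [2+2] with ethoxyacetylene. Ynol ether: C-trimethylated propanoylphloroglucinol, O-methylation, allylic bromination, Stille coupling with tributyl(methoxyethynyl)stannane; neutral palladium catalysis is used because a lithium acetylide would add to the ring B carbonyl groups.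
5. Ring order: rings A and B first (dearomatising C-methylation of the two acylphloroglucinols), ring C last.

Key step: step 11

Remark: exhaustive O-methylation (steps 3 and 7) is taken to give the cross-conjugated bis-ether with both methoxy groups next to the CMe2 carbon; a regioisomeric bis-ether would behave alike in the later steps and give the same triketone in step 12.

Remark: compounds 10, 22 and 24 are racemic; their stereocentres are destroyed when ring C aromatises, and the target has none.

## Route

Step 1
Reactants: 1 1-(2,4,6-trihydroxyphenyl)butan-1-one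
Product: 2 butanoylfilicinic acid (2-butanoyl-3,5-dihydroxy-4,4-dimethylcyclohexa-2,5-dien-1-one)
Conditions: NaOMe (3 equiv), MeI (2.2 equiv), MeOH, 0 °C to rt; then aq HCl
Reagents that add atoms: iodomethane, CI
Why: Double C-methylation of the phloroglucinol anion at one unsubstituted ring carbon (dearomatising alkylation, the classical entry to acylfilicinic acids) should give the gem-dimethyl triketone without forming a stereocentre.

Step 2
Reactants: 2 butanoylfilicinic acid; 3 tert-butyl acrylate
Product: 4 tert-butyl 3-(5-butanoyl-2,4-dihydroxy-3,3-dimethyl-6-oxocyclohexa-1,4-dien-1-yl)propanoate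
Conditions: DBU (0.3 equiv), MeCN, 50 °C; 3 (0.9 equiv) added slowly
Reagents that add atoms: none
Why: Base-catalysed Michael addition of the soft triketone enolate through its only unsubstituted ring carbon, with the acrylate kept limiting to hold back a second addition at the same carbon.

Step 3
Reactants: 4 Michael adduct
Product: 5 tert-butyl 3-(5-butanoyl-2,4-dimethoxy-3,3-dimethyl-6-oxocyclohexa-1,4-dien-1-yl)propanoate
Conditions: TMSCHN2 (excess), PhMe/MeOH 4:1, 0 °C to rt
Reagents that add atoms: (trimethylsilyl)diazomethane, C[Si](C)(C)C=[N+]=[N-]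
Why: O-Methylation of the two acidic enols by the diazoalkane (proton transfer, then collapse of the ion pair at oxygen) should alkylate oxygen only and leave the nucleophilic ring carbon untouched.

Step 4
Reactants: 5 bis(methyl ether) ester
Product: 6 3-(5-butanoyl-2,4-dimethoxy-3,3-dimethyl-6-oxocyclohexa-1,4-dien-1-yl)propanoic acid
Conditions: TFA/CH2Cl2 1:4, anhydrous, 0 °C to rt
Reagents that add atoms: none
Why: Acidolysis of the tert-butyl ester by E1 loss of isobutene; in the absence of water the vinylogous methyl esters should not hydrolyse.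

Step 5
Reactants: 6 propanoic acid; 7 ethoxyacetylene
Product: 10 2-butanoyl-6-[(2-ethoxy-4-oxocyclobut-2-en-1-yl)methyl]-3,5-dimethoxy-4,4-dimethylcyclohexa-2,5-dien-1-one (racemic), via acid chloride 8 (not isolated), via alkylketene 9 (not isolated)
Conditions: 1-chloro-N,N,2-trimethylprop-1-en-1-amine (1.1 equiv), CH2Cl2, 0 °C; then added slowly to 7 (5 equiv), Et3N (1.5 equiv), CH2Cl2, 0 °C to rt
Reagents that add atoms: none
Why: The neutral chloroenamine should give the acid chloride without touching the dienone, and dehydrochlorination to the monoalkylketene followed by thermal ketene–ynol ether [2+2] cycloaddition (ketene carbonyl carbon to the unsubstituted alkyne carbon) gives the 3-ethoxy-4-alkylcyclobutenone, whose one new stereocentre is formed racemic and is lost in step 11.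

Step 6
Reactants: 11 1-(2,4,6-trihydroxyphenyl)propan-1-one
Product: 12 3,5-dihydroxy-4,4,6-trimethyl-2-propanoylcyclohexa-2,5-dien-1-one
Conditions: NaOMe (4 equiv), MeI (3.1 equiv), MeOH, 0 °C to rt; then aq HCl
Reagents that add atoms: iodomethane, CI
Why: Three successive C-methylations of the phloroglucinol anion (dearomatising alkylation); every order of methylation converges on the same 4,4,6-trimethyl pattern, so only the degree of methylation, set by the stoichiometry, has to be controlled.

Step 7
Reactants: 12 trimethyl triketone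
Product: 13 3,5-dimethoxy-4,4,6-trimethyl-2-propanoylcyclohexa-2,5-dien-1-one
Conditions: TMSCHN2 (excess), PhMe/MeOH 4:1, 0 °C to rt
Reagents that add atoms: (trimethylsilyl)diazomethane, C[Si](C)(C)C=[N+]=[N-]
Why: O-Methylation of both acidic enols by the diazoalkane, as in step 3; the fully substituted ring carbons cannot be C-alkylated.

Step 8
Reactants: 13 bis(methyl ether)
Product: 14 2-(bromomethyl)-3,5-dimethoxy-4,4-dimethyl-6-propanoylcyclohexa-2,5-dien-1-one
Conditions: NBS (1.05 equiv), AIBN (5 mol%), PhCF3, 80 °C; used crude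
Reagents that add atoms: N-bromosuccinimide, O=C1CCC(=O)N1Br
Why: Wohl–Ziegler bromination; the only allylic C–H bonds are those of the methyl on the enol ether double bond (the neighbouring ring carbon is quaternary), and the non-polar medium favours the radical chain over ionic attack on the enol ether.

Step 9
Reactants: 15 2-chloro-1,1-dimethoxyethane
Product: 19 tributyl(methoxyethynyl)stannane, via 1-chloro-2-methoxyethene 16 (not isolated), via methoxyethyne 17 (not isolated), via lithium methoxyacetylide 18 (not isolated)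
Conditions: Et2NH, n-BuLi (3.1 equiv each), THF, 0 °C; then Bu3SnCl (1.2 equiv), −78 °C to rt
Reagents that add atoms: tributyltin chloride, CCCC[Sn](Cl)(CCCC)CCCC
Why: Lithium diethylamide should remove methanol and then HCl from the chloroacetal (two β-eliminations) and deprotonate the methoxyethyne so formed, and the acetylide is stannylated at carbon.

Step 10
Reactants: 14 allylic bromide; 19 tributyl(methoxyethynyl)stannane
Product: 20 3,5-dimethoxy-2-(3-methoxyprop-2-yn-1-yl)-4,4-dimethyl-6-propanoylcyclohexa-2,5-dien-1-one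
Conditions: Pd2(dba)3 (2.5 mol%), tri(2-furyl)phosphine (10 mol%), THF, 50 °C
Reagents that add atoms: none
Why: Stille coupling of an allylic bromide with an alkynylstannane; zerovalent palladium inserts into the C–Br bond, the alkynyl group is delivered to the unhindered CH2 terminus of the allyl ligand, and the neutral conditions spare the carbonyl groups.

Step 11
Reactants: 10 3-ethoxycyclobutenone carrying ring A; 20 methyl ynol ether carrying ring B
Product: 25 benzannulated phenol (3-ethoxy-5-methoxyphenol core bearing both O-methylated wings), via vinylketene 21 (not isolated), via vinylcyclobutenone 22 (not isolated), via dienylketene 23 (not isolated), via cyclohexadienone 24 (not isolated)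
Conditions: PhMe (0.5 M), 110 °C, sealed tube, Ar; 20 (1.2 equiv)
Reagents that add atoms: none
Why: Proposed new method: heating should open cyclobutenone 10 by 4π electrocyclic cleavage of its C(=O)–CH bond to the 3-ethoxyvinylketene 21, which adds ynol ether 20 by [2+2] cycloaddition to give 22; a second 4π opening gives dienylketene 23, whose thermal disrotatory 6π electrocyclisation closes the six-membered ring C, and enolisation of dienone 24 delivers the phenol. The closest known reaction type is the Danheiser benzannulation of cyclobutenones with alkoxyalkynes, together with the known thermal opening of 4-substituted 3-alkoxycyclobutenones to alkoxyvinylketenes; what is new is a 3-alkoxycyclobutenone as the four-carbon partner of the intermolecular reaction, which places oxygen on Cb, Cd and Cf. The bonds made are Cb–Cc and Cd–Ce in the cycloaddition and Ca–Cb in the electrocyclisation, the last one re-forming the bond cleaved in the first opening. The step needs head-to-tail regiochemistry in the [2+2] addition, and the ynol ether secures it because its nucleophilic carbon, the one bearing the ring B methylene, bonds to the electrophilic ketene carbonyl carbon. Outward rotation of the ring A methylene in the first opening keeps it away from the ketene, so that a [1,5]-hydrogen shift should not compete. No stereocentre remains, since the sp3 centres of 10, 22 and 24 become aromatic carbons.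

Step 12
Reactants: 25 benzannulated phenol
Product: 26 2-[(ring A)methyl]-4-[(ring B)methyl]benzene-1,3,5-triol with both wings as free triketone enols
Conditions: BBr3 (12 equiv), CH2Cl2, −78 °C to 0 °C; then MeOH, H2O
Reagents that add atoms: none
Why: BBr3 cleaves the alkyl–oxygen bonds of the two aryl ethers and the four vinylogous methyl esters (coordination at oxygen, bromide attack at the alkyl carbon), and hydrolysis of the borates frees the six hydroxyl groups.

Step 13
Reactants: 26 bridged phloroglucinol
Product: 27 target CNP0373153.0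
Conditions: butanoyl chloride (1.5 equiv), AlCl3 (8 equiv), CH2Cl2/PhNO2, 0 °C to rt; then 1 M HCl
Reagents that add atoms: butanoyl chloride, CCCC(=O)Cl
Why: Friedel–Crafts acylation of a phloroglucinol at Ce, the only unsubstituted sp2 carbon of the molecule; any O-acyl group on a phenol or enol should be transferred to carbon under AlCl3 (Fries) or be lost on aqueous work-up.

## Compound list

In the names below, "ring A unit" is 5-butanoyl-2,4-dimethoxy-3,3-dimethyl-6-oxocyclohexa-1,4-dien-1-yl and "ring B unit" is 2,4-dimethoxy-3,3-dimethyl-6-oxo-5-propanoylcyclohexa-1,4-dien-1-yl.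

1 | 1-(2,4,6-trihydroxyphenyl)butan-1-one | CCCC(=O)c1c(O)cc(O)cc1O | starting material
2 | 2-butanoyl-3,5-dihydroxy-4,4-dimethylcyclohexa-2,5-dien-1-one (butanoylfilicinic acid) | CCCC(=O)C1=C(O)C(C)(C)C(O)=CC1=O | intermediate
3 | tert-butyl acrylate | C=CC(=O)OC(C)(C)C | starting material
4 | tert-butyl 3-(5-butanoyl-2,4-dihydroxy-3,3-dimethyl-6-oxocyclohexa-1,4-dien-1-yl)propanoate | CCCC(=O)C1=C(O)C(C)(C)C(O)=C(CCC(=O)OC(C)(C)C)C1=O | intermediate
5 | tert-butyl 3-(ring A unit)propanoate | CCCC(=O)C1=C(OC)C(C)(C)C(OC)=C(CCC(=O)OC(C)(C)C)C1=O | intermediate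
6 | 3-(ring A unit)propanoic acid | CCCC(=O)C1=C(OC)C(C)(C)C(OC)=C(CCC(=O)O)C1=O | intermediate
7 | ethoxyacetylene (ethoxyethyne) | CCOC#C | starting material
8 | 3-(ring A unit)propanoyl chloride | CCCC(=O)C1=C(OC)C(C)(C)C(OC)=C(CCC(=O)Cl)C1=O | intermediate
9 | 2-butanoyl-3,5-dimethoxy-4,4-dimethyl-6-(3-oxoprop-2-en-1-yl)cyclohexa-2,5-dien-1-one (alkylketene) | CCCC(=O)C1=C(OC)C(C)(C)C(OC)=C(CC=C=O)C1=O | intermediate
10 | 2-butanoyl-6-[(2-ethoxy-4-oxocyclobut-2-en-1-yl)methyl]-3,5-dimethoxy-4,4-dimethylcyclohexa-2,5-dien-1-one, racemic | CCOC1=CC(=O)C1CC1=C(OC)C(C)(C)C(OC)=C(C(=O)CCC)C1=O | intermediate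
11 | 1-(2,4,6-trihydroxyphenyl)propan-1-one | CCC(=O)c1c(O)cc(O)cc1O | starting material
12 | 3,5-dihydroxy-4,4,6-trimethyl-2-propanoylcyclohexa-2,5-dien-1-one | CCC(=O)C1=C(O)C(C)(C)C(O)=C(C)C1=O | intermediate
13 | 3,5-dimethoxy-4,4,6-trimethyl-2-propanoylcyclohexa-2,5-dien-1-one | CCC(=O)C1=C(OC)C(C)(C)C(OC)=C(C)C1=O | intermediate
14 | 2-(bromomethyl)-3,5-dimethoxy-4,4-dimethyl-6-propanoylcyclohexa-2,5-dien-1-one | CCC(=O)C1=C(OC)C(C)(C)C(OC)=C(CBr)C1=O | intermediate
15 | 2-chloro-1,1-dimethoxyethane | COC(CCl)OC | starting material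
16 | 1-chloro-2-methoxyethene (mixture of E and Z isomers) | COC=CCl | intermediate
17 | methoxyethyne | COC#C | intermediate
18 | lithium methoxyacetylide | [Li]C#COC | intermediate
19 | tributyl(methoxyethynyl)stannane | COC#C[Sn](CCCC)(CCCC)CCCC | intermediate
20 | 3,5-dimethoxy-2-(3-methoxyprop-2-yn-1-yl)-4,4-dimethyl-6-propanoylcyclohexa-2,5-dien-1-one | COC#CCC1=C(OC)C(C)(C)C(OC)=C(C(=O)CC)C1=O | intermediate
21 | 2-butanoyl-6-[(2Z)-3-ethoxy-5-oxopenta-2,4-dien-1-yl]-3,5-dimethoxy-4,4-dimethylcyclohexa-2,5-dien-1-one (3-ethoxyvinylketene, ring A methylene trans to the ketene carbon) | O=C=C/C(OCC)=C/CC1=C(OC)C(C)(C)C(OC)=C(C(=O)CCC)C1=O | intermediate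
22 | 4-[1-ethoxy-3-(ring A unit)prop-1-en-1-yl]-3-methoxy-2-[(ring B unit)methyl]cyclobut-2-en-1-one, racemic | COC1=C(CC2=C(OC)C(C)(C)C(OC)=C(C(=O)CC)C2=O)C(=O)C1/C(OCC)=C/CC1=C(OC)C(C)(C)C(OC)=C(C(=O)CCC)C1=O | intermediate
23 | dienylketene: 5-ethoxy-3-methoxy-7-(ring A unit)-2-[(ring B unit)methyl]hepta-1,3,5-trien-1-one, central double bond cis | O=C=C(CC1=C(OC)C(C)(C)C(OC)=C(C(=O)CC)C1=O)/C(OC)=C\C(OCC)=C\CC1=C(OC)C(C)(C)C(OC)=C(C(=O)CCC)C1=O | intermediate
24 | 5-ethoxy-3-methoxy-6-[(ring A unit)methyl]-2-[(ring B unit)methyl]cyclohexa-2,4-dien-1-one, racemic | O=C1C(CC2=C(OC)C(C)(C)C(OC)=C(C(=O)CC)C2=O)=C(OC)C=C(OCC)C1CC1=C(OC)C(C)(C)C(OC)=C(C(=O)CCC)C1=O | intermediate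
25 | 3-ethoxy-5-methoxy-2-[(ring A unit)methyl]-6-[(ring B unit)methyl]phenol (C4 of the phenol unsubstituted) | COc1cc(OCC)c(CC2=C(OC)C(C)(C)C(OC)=C(C(=O)CCC)C2=O)c(O)c1CC1=C(OC)C(C)(C)C(OC)=C(C(=O)CC)C1=O | intermediate
26 | 2-[(5-butanoyl-2,4-dihydroxy-3,3-dimethyl-6-oxocyclohexa-1,4-dien-1-yl)methyl]-4-[(2,4-dihydroxy-3,3-dimethyl-6-oxo-5-propanoylcyclohexa-1,4-dien-1-yl)methyl]benzene-1,3,5-triol | Oc1cc(O)c(CC2=C(O)C(C)(C)C(O)=C(C(=O)CCC)C2=O)c(O)c1CC1=C(O)C(C)(C)C(O)=C(C(=O)CC)C1=O | intermediate
27 | 2-butanoyl-6-{[3-butanoyl-2,4,6-trihydroxy-5-[(2,4-dihydroxy-3,3-dimethyl-6-oxo-5-propanoylcyclohexa-1,4-dien-1-yl)methyl]phenyl]methyl}-3,5-dihydroxy-4,4-dimethylcyclohexa-2,5-dien-1-one (CNP0373153.0) | CCCC(=O)C1=C(O)C(C)(C)C(O)=C(Cc2c(O)c(CC3=C(O)C(C)(C)C(O)=C(C(=O)CC)C3=O)c(O)c(C(=O)CCC)c2O)C1=O | target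

## Step count

Total: 13 steps. Longest linear sequence: 8 steps (steps 1, 2, 3, 4, 5, 11, 12, 13).

## Steps most likely to fail

**Step 11 (proposed new method).** The donor-stabilised cyclobutenone may open too slowly, and the vinylketene may be consumed by dimerisation or by esterifying the phenol product before it finds the ynol ether. In that case ring C is not built but taken ready-made, and the bridges are made by the long-known alkaline formaldehyde condensation of acylfilicinic acids with acylphloroglucinols. The fallback sets out from 1, 2 and 11 and comes back to the route at 27. Compound 2 and an excess of 1 are treated with aqueous formaldehyde in dilute NaOH at 0 °C to give the mono-bridged 2-butanoyl-6-[(3-butanoyl-2,4,6-trihydroxyphenyl)methyl]-3,5-dihydroxy-4,4-dimethylcyclohexa-2,5-dien-1-one F1. Compound 11 is C-dimethylated (NaOMe, MeI 2.2 equiv, MeOH) to 3,5-dihydroxy-4,4-dimethyl-2-propanoylcyclohexa-2,5-dien-1-one F2. F1, F2 and formaldehyde under the same alkaline conditions should give 27, to be separated from the symmetrical products of bridge exchange.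

**Step 13.** Before Ce is acylated, the very electron-rich free core may be protonated at Ca or Cc under AlCl3/HCl, which would cleave or scramble the methylene bridges, and the seven hydroxyl groups may hold the acyl group on oxygen. The fallback sets out from 25 and comes back at 27. Compound 25 is acylated first, while the wings are non-acidic enol ethers and the core has a single hydroxyl, with butanoyl chloride and SnCl4 in CH2Cl2 at −40 °C. This should give 1-{2-ethoxy-4-hydroxy-6-methoxy-3-[(ring A unit)methyl]-5-[(ring B unit)methyl]phenyl}butan-1-one F3. BBr3 (CH2Cl2, −78 °C to 0 °C) then removes all six alkyl groups from a core that the acyl group has made less prone to ipso protonation, giving 27.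

**Step 8.** Ionic bromination at the enol ether double bond or at the propanoyl α-carbon may outrun the radical substitution at the ring methyl, and the allylic bromide may hydrolyse on handling. The fallback introduces the CH2 group by cross-coupling; it sets out from 11 and comes back at 14. Compound 11 is C-dimethylated (NaOMe, MeI 2.2 equiv, MeOH) to 3,5-dihydroxy-4,4-dimethyl-2-propanoylcyclohexa-2,5-dien-1-one F4 and O-methylated with TMSCHN2 to 3,5-dimethoxy-4,4-dimethyl-2-propanoylcyclohexa-2,5-dien-1-one F5. Iodination of its only ring C–H with N-iodosuccinimide in MeCN gives 2-iodo-3,5-dimethoxy-4,4-dimethyl-6-propanoylcyclohexa-2,5-dien-1-one F6. Stille coupling with tributyl(hydroxymethyl)stannane (Pd(PPh3)4, dioxane, 90 °C) gives 2-(hydroxymethyl)-3,5-dimethoxy-4,4-dimethyl-6-propanoylcyclohexa-2,5-dien-1-one F7, and CBr4/PPh3 in CH2Cl2 at 0 °C (Appel reaction) converts it into 14.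

## Further compounds

F1 | step 11 | 2-butanoyl-6-[(3-butanoyl-2,4,6-trihydroxyphenyl)methyl]-3,5-dihydroxy-4,4-dimethylcyclohexa-2,5-dien-1-one | CCCC(=O)C1=C(O)C(C)(C)C(O)=C(Cc2c(O)cc(O)c(C(=O)CCC)c2O)C1=O
F2 | step 11 | 3,5-dihydroxy-4,4-dimethyl-2-propanoylcyclohexa-2,5-dien-1-one | CCC(=O)C1=C(O)C(C)(C)C(O)=CC1=O
F3 | step 13 | 1-{2-ethoxy-4-hydroxy-6-methoxy-3-[(ring A unit)methyl]-5-[(ring B unit)methyl]phenyl}butan-1-one | CCCC(=O)c1c(OCC)c(CC2=C(OC)C(C)(C)C(OC)=C(C(=O)CCC)C2=O)c(O)c(CC2=C(OC)C(C)(C)C(OC)=C(C(=O)CC)C2=O)c1OC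
F4 | step 8 | 3,5-dihydroxy-4,4-dimethyl-2-propanoylcyclohexa-2,5-dien-1-one (same compound as F2) | CCC(=O)C1=C(O)C(C)(C)C(O)=CC1=O
F5 | step 8 | 3,5-dimethoxy-4,4-dimethyl-2-propanoylcyclohexa-2,5-dien-1-one | CCC(=O)C1=C(OC)C(C)(C)C(OC)=CC1=O
F6 | step 8 | 2-iodo-3,5-dimethoxy-4,4-dimethyl-6-propanoylcyclohexa-2,5-dien-1-one | CCC(=O)C1=C(OC)C(C)(C)C(OC)=C(I)C1=O
F7 | step 8 | 2-(hydroxymethyl)-3,5-dimethoxy-4,4-dimethyl-6-propanoylcyclohexa-2,5-dien-1-one | CCC(=O)C1=C(OC)C(C)(C)C(OC)=C(CO)C1=O
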